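The readings are calculated on assumed constants; the scatter is artificial.

**The vessel.** A closed, stirred vessel holds X and J and takes up G, held at constant pressure, as dissolved D; Q is the product.

in all of them: X 0.50 mM; G 0.12 mM (held)

| run | J | remark | time |
|---|---|---|---|
| winter | 0.050 mM | run made earlier |  |
| flask | 0.0250 mM |  | 3.0 min |

winter run (percent of the X charged)

| time / s | Q / % |
|---|---|
| 10.0 | 9 |
| 15.0 | 13 |
| 20.0 | 15 |
| 30.0 | 24 |
| 40.0 | 33 |

(each reading ± 1.5 percentage points)

- the numbers in the tables scatter with a standard deviation of 1.5 percentage points
- at the start none of G is in solution
- no earlier run changes the charge of J; that part of a forecast is a guess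
- D is what G becomes in solution

- cedar: doubling the saturation concentration of G, all else as stated
- elm: doubling the transfer coefficient of G, all else as stated

- the Q standing at 3.0 min, as a percentage of the X charged
- concentration of D in solution at 50 s, in percent of saturation
- the change that raises the amount of Q at 3.0 min, in percent of the X charged most ("none" if none brings more than 2 percentage points) (cedar / elm / none)
- amount of Q at 3.0 min, in percent of the X charged, after cedar

**Starting rate.** The last winter reading, 33% at 40.0 s, lies on a nearly straight trace. Read from it is the turnover time τ, the time in which that rate would turn over the charge of X: 121 s. This is shorter than the 3.0 min of the flask, so a rate that starts as in the winter run must fall before the end of the flask.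

**Two slowings.** The flask holds half the J of the winter run, and no run shows what that does, so the reckoning here leaves the rate unchanged, a guess. The winter readings show no bend, and the second slowing is assumed: a pseudo-first-order rate that follows the X left, falling as exp(−t/τ). By 3.0 min the rate stands at a factor 0.227 of its start. The accumulated turnover is 77.3%, and this reckoning commits to that as Q.

**The forecast.** It puts Q at 90% (68% to 100%), above the 77.3% of this reckoning, D at 50 s at 30% of saturation, the best change at none, and Q after cedar at 95%. Its ground: “I lean towards transfer limitation, but halving J is untested”.

**What stood.** The flask gives Q 60.9%, D at 33.8% of saturation, best change cedar (gain 8.2 percentage points; elm 0.12 points), and 69.2% after cedar.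

    G ⇌ D, rate k1*(csat - [D]) (kL = 0.0516 s⁻¹)
    X + D ⇌ Q (K = 22000 L mol⁻¹, k = 857 L mol⁻¹ s⁻¹)
    Q ⇌ L (K = 0.940, k = 0.00182 s⁻¹)
    D + J → E (k = 344 L mol⁻¹ s⁻¹)

At 3.00 min the flask holds X 26.0%, so 74.0% of the charge has turned over, against 77.3% reckoned; that turnover stands as Q 60.9% and L, a second product, 13.1%. The same vessel read at 50 s is reckoned with τ to keep 66.2% of its X. It holds X 60.5%, Q 37.8% and L 1.75%.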